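**Assumptions:** The target has no stereocentres, so the "single enantiomer" requirement is trivially met. 3,5-Dimethoxyphenol, prenyl bromide, 4-hydroxy-2-methoxybenzaldehyde, MOMCl, the Bestmann–Ohira reagent and N-methoxy-N-methylcarbamoyl chloride are taken as commercial.

## Retrosynthesis
- The usual chalcone/Baker–Venkataraman route is avoided. Instead, the flavone is made by oxa-Michael closure of an o-hydroxyaryl ynone (C4a–C4 bond and C2 alkyne), formed in situ from an o-MOM-oxyaryl ynone.
- The ynone comes from a directed-ortho-metalated A-ring aryllithium and an alkynyl Weinreb amide (B ring).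
- The A ring is built by two successive MOM-directed lithiations of 3,5-dimethoxyphenol. The first installs the C8 prenyl group and the second the C4a acyl group. The MOM-O becomes O1, so the prenyl-bearing carbon is necessarily next to the ring oxygen.
- The final step is chelation-controlled removal of the 5-OMe. Ring order: A ring (benzene) first, then the pyranone C ring (last ring, closed in step 7). The B ring is made separately as an aryl alkyne.

## Route

**Step 1**
Reactants: 1 (3,5-dimethoxyphenol)
Product: 2 (1-(methoxymethoxy)-3,5-dimethoxybenzene)
Conditions: MOMCl, i-Pr2NEt, CH2Cl2, 0 °C → rt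
Reagents that add atoms: MOMCl, ClCOC
Why: Phenol O-alkylation installs a MOM group, which serves as the strongest directing group for the next lithiations and later becomes the ring O1.

**Step 2**
Reactants: 2; 3 (prenyl bromide, CC(C)=CCBr)
Product: 4 (2-prenyl-1-(methoxymethoxy)-3,5-dimethoxybenzene)
Conditions: n-BuLi, THF, 0 °C, 1 h; then CuI (10 mol %), 3, –78 °C → rt
Reagents that add atoms: none beyond reactant 3
Why: Directed ortho-metalation occurs at C2, between OMOM and OMe, because MOM chelates Li more strongly than OMe and C2 and C6 are equivalent. Cu-catalysed SN2 alkylation on the primary carbon of prenyl bromide gives the linear prenyl group, because the hindered aryl nucleophile disfavours attack at the tertiary γ-carbon.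

**Step 3**
Reactants: 5 (4-hydroxy-2-methoxybenzaldehyde)
Product: 6 (4-(methoxymethoxy)-2-methoxybenzaldehyde)
Conditions: MOMCl, i-Pr2NEt, CH2Cl2, 0 °C → rt
Reagents that add atoms: MOMCl, ClCOC
Why: The phenol is protected as a MOM ether, which survives BuLi and K2CO3/MeOH and is removed together with the A-ring MOM later.

**Step 4**
Reactants: 6
Product: 7 (1-ethynyl-2-methoxy-4-(methoxymethoxy)benzene)
Conditions: Bestmann–Ohira reagent, K2CO3, MeOH, rt
Reagents that add atoms: dimethyl (1-diazo-2-oxopropyl)phosphonate, COP(=O)(OC)C(=[N+]=[N-])C(C)=O
Why: Seyferth–Gilbert homologation (Ohira–Bestmann variant) converts the aldehyde to the terminal alkyne under mild base.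

**Step 5**
Reactants: 7
Product: 8 (N-methoxy-N-methyl-3-[2-methoxy-4-(methoxymethoxy)phenyl]propiolamide)
Conditions: n-BuLi, THF, –78 °C; then ClC(O)N(OMe)Me, –78 → 0 °C
Reagents that add atoms: N-methoxy-N-methylcarbamoyl chloride, CON(C)C(=O)Cl
Why: Lithium acetylide acylation by the carbamoyl chloride gives the alkynyl Weinreb amide, which allows a single clean 1,2-addition in step 6.

**Step 6**
Reactants: 4; 8
Product: 9 (1-[2-(MOMO)-4,6-dimethoxy-3-prenylphenyl]-3-[2-methoxy-4-(MOMO)phenyl]prop-2-yn-1-one)
Conditions: n-BuLi (1.4 equiv), THF, 0 °C, 1 h; then 8, –78 → 0 °C; NH4Cl(aq)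
Reagents that add atoms: none (8 is the reactant)
Why: A second directed ortho-metalation occurs at C6 (between OMOM and OMe, and remote from the prenyl group). The aryllithium adds to the Weinreb amide to give a stable chelated tetrahedral intermediate that collapses to the ynone on workup. The acyl carbon ends up ortho to O1 and flanked by the future 5-OMe, so the regiochemistry is fixed.

**Step 7**
Reactants: 9
Product: 10 (4'-hydroxy-2',5,7-trimethoxy-8-prenylflavone)
Conditions: 2 M HCl (aq), THF/MeOH (1:1), 60 °C, 6 h
Reagents that add atoms: none
Why: Acidolysis removes both aryl MOM ethers. The free 2-OH then closes onto the β-carbon of the protonated ynone, possibly via the β-methoxy-enone formed by MeOH addition followed by addition–elimination. This is a 6-endo oxa-Michael closure and the regiochemistry is Michael-controlled. The pyranone ring forms here, with no new stereocentres.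

**Step 8**
Reactants: 10
Product: 11 (target)
Conditions: BCl3 (3.5 equiv), CH2Cl2, –78 → 0 °C, 1.5 h; then MeOH, aq NaHCO3
Reagents that add atoms: none (BCl3 removes the methyl group)
Why: Chelation-controlled demethylation (BCl3 coordinated to the C4 carbonyl) cleaves only the peri 5-OMe. The 7-OMe, 2'-OMe and prenyl group are untouched at low temperature, and no stereocentre is involved.

## Compound list
1 | 3,5-dimethoxyphenol | COc1cc(O)cc(OC)c1 | starting material
2 | 1-(methoxymethoxy)-3,5-dimethoxybenzene | COCOc1cc(OC)cc(OC)c1 | intermediate
3 | prenyl bromide | CC(C)=CCBr | starting material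
4 | 2-prenyl-1-(methoxymethoxy)-3,5-dimethoxybenzene | COCOc1cc(OC)cc(OC)c1CC=C(C)C | intermediate
5 | 4-hydroxy-2-methoxybenzaldehyde | COc1cc(O)ccc1C=O | starting material
6 | 4-(methoxymethoxy)-2-methoxybenzaldehyde | COc1cc(OCOC)ccc1C=O | intermediate
7 | 1-ethynyl-2-methoxy-4-(methoxymethoxy)benzene | COc1cc(OCOC)ccc1C#C | intermediate
8 | N-methoxy-N-methyl-3-[2-methoxy-4-(MOMO)phenyl]propiolamide | COc1cc(OCOC)ccc1C#CC(=O)N(C)OC | intermediate
9 | 1-[2-(MOMO)-4,6-dimethoxy-3-prenylphenyl]-3-[2-methoxy-4-(MOMO)phenyl]prop-2-yn-1-one | COc1cc(OCOC)ccc1C#CC(=O)c1c(OC)cc(OC)c(CC=C(C)C)c1OCOC | intermediate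
10 | 4'-hydroxy-2',5,7-trimethoxy-8-prenylflavone | COc1cc(O)ccc1-c1cc(=O)c2c(OC)cc(OC)c(CC=C(C)C)c2o1 | intermediate
11 | target (achiral) | COc1cc(O)ccc1-c1cc(=O)c2c(O)cc(OC)c(CC=C(C)C)c2o1 | target

**Total steps:** 8.
**Longest linear sequence:** 6 steps (5 → 6 → 7 → 8 → 9 → 10 → 11).

## Three steps most likely to fail
1. **Step 8 (selective 5-O-demethylation with BCl3).** The prenyl alkene may add HCl, the free 4'-OH may interfere, or 7-OMe/2'-OMe may be cleaved. Fallback (changes the approach): start from 5-methoxyresorcinol bis-MOM ether, install the ynone first at the doubly MOM-flanked C2, and close the flavone so that the 5-OH is released by mild MOM cleavage. Then brominate C8 (NBS) and install the prenyl group by Stille coupling with prenyl-SnBu3.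
2. **Step 2 (prenylation of the aryllithium).** SN2′ attack would give the reverse-prenyl isomer, and lithiation at C4 or at the benzylic position would compete. Fallback: trap the aryllithium with I2 to give the 2-iodoarene, then use Pd-catalysed Stille coupling with prenyl-SnBu3, which replaces the polar alkylation with cross-coupling.
3. **Step 6 (second lithiation and ynone formation).** The lithiation may be unselective (C6 vs C4), or the aryllithium may add in conjugate fashion to the alkynyl amide. Fallback: lithiate C6 and quench with DMF to give the aryl aldehyde. Add the lithium acetylide of 7 to give the propargylic alcohol, then oxidise with Dess–Martin periodinane to the same ynone 9.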